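All runs come from a simulation for an exercise; noise was put on by code.

No rate constant is given here, so you take the pace of the flask from the runs. Electrophile and nucleophile give target and acid set free, and free base can take up that acid.

all flasks: electrophile 0.10 M

| flask | free base | protonated nucleophile | remark | time |
|---|---|---|---|---|
| birch | 1.7 equiv | 1.2 equiv | run made earlier |  |
| cedar | 2.9 equiv | 1.2 equiv | run made earlier |  |
| green | 2.00 equiv | 1.20 equiv |  | 8.0 min |
| red | 2.60 equiv | 1.20 equiv |  | 8.0 min |
| violet | 3.40 equiv | 1.20 equiv |  | 8.0 min |

| run | time / min | electrophile / % | target / % |
|---|---|---|---|
| birch | 0.417 | 99.4 | 0 |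
| birch | 0.667 | 99.6 | 0.4 |
| birch | 1.33 | 99.5 | 0.2 |
| birch | 2.00 | 98.6 | 1.1 |
| birch | 3.00 | 98.2 | 1.3 |
| birch | 6.00 | 96.1 | 2.6 |
| cedar | 0.417 | 99.7 | 0 |
| cedar | 0.667 | 99.4 | 0.1 |
| cedar | 1.33 | 99.5 | 0.1 |
| cedar | 2.00 | 99.1 | 1.5 |
| cedar | 3.00 | 97.5 | 1.5 |
| cedar | 6.00 | 95.4 | 3.6 |

(readings scatter by 0.3 percentage points)

- a species is counted by the electrophile in it: one side product A counts as two
- what was read earlier has a scatter of 0.3 percentage points, one standard deviation
- candidate steps: acid set free + target -> side product B; electrophile + nucleophile -> acid set free + target; electrophile + target -> side product A; target <-> isomer of the product; nucleophile + acid set free <-> protonated nucleophile; acid set free + free base <-> salt of the base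

1. part of the electrophile that has reacted at the end, green
2. part of the electrophile that has reacted at the end, red
3. part of the electrophile that has reacted at the end, violet
4. what raising the equivalents of free base from its lowest to its highest value here does to the part of the electrophile that has reacted (changes below 5 percentage points count as none) (no change / it falls / it rises)

Read the last rows against each other. At 6.00 min birch has lost 3.90% of its electrophile and cedar 4.60%. That difference of 0.7 percentage points stands little above the scatter of 0.3 points on a reading.

Now read down the birch column. Its loss at 6.00 min is twice its loss at 3.00 min, so the loss grows about in step with time, and you may stretch it to 8.0 min.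

Then read target against electrophile. Birch shows 2.6% of target and cedar 3.6%, which leaves gaps of 1.3 points and 1 point. Both are above the scatter, so in these readings part of the lost electrophile seems to stand in something other than target.

Join the two runs by a straight line in free base and stretch it to the asked time and the asked range of base. This gives 1.1 points: this is the base span, the extra loss that this line gives across the asked range of free base at the asked time, and it carries the scatter of the readings. My line puts green at 5.43% and violet at 6.53%. The span is smaller than the margin of 5 points, so I expect no change.

The forecast gives 5.3%, 5.7% and 6.2%, and its verdict is no change: “The spread is about 1 point, well under 5”. Its spread of 0.9 points is a little smaller than my span, but the verdict is the same.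

    acid set free + target → side product B (k = 2.30 M⁻¹ min⁻¹)
    electrophile + nucleophile → acid set free + target (k = 1.20 M⁻¹ min⁻¹)
    electrophile + target → side product A (k = 0.0990 M⁻¹ min⁻¹)
    target ⇌ isomer of the product (K = 13.0, k = 0.130 min⁻¹)
    nucleophile + acid set free ⇌ protonated nucleophile, settled at all times (K = 16000 M⁻¹)
    acid set free + free base ⇌ salt of the base (K = 27000 M⁻¹, k = 8.80 M⁻¹ min⁻¹)

The flask gives 5.63% in green, 6.37% in red and 7.23% in violet, so the verdict is no change: the change of 1.6 points is larger than the base span of 1.1 points read from the runs and smaller than 5 points. In red at 3.03 min, target goes to isomer of the product, counting the forward step alone, 13 times faster than to side product A, a selectivity factor, and at 8.00 min red holds 3.93% of target and 2.09% of isomer of the product. In green, that step makes no difference to the part of the electrophile that has reacted. The neighbour of red with 0.25 M of electrophile, equivalents and time held, reaches 11.4%, which stands 4.66 base spans above red.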